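## Structural features

The target is an achiral, symmetrical ether: two identical benzene rings joined through a CH2–O–CH2 chain, with no stereocentres. Each ring is numbered C1 (CH2O arm), C2 and C3 (Br), C4 and C5 (OH), C6 (H), so five contiguous positions carry three kinds of substituent in a fixed order. The free catechols oxidise easily to ortho-quinones, above all when deprotonated, and the four aryl bromides would not survive hydrogenolysis or uncontrolled halogen–metal exchange. Because the C4 hydroxyl is para to C1, each benzylic C–O bond ionises readily to a para-quinone methide. The central ether is therefore cleaved by Brønsted and Lewis acids and cannot be carried through a boron trihalide dealkylation. The real difficulty is twofold: placing the arm, two adjacent bromines and two adjacent oxygens around one ring without relying on ambiguous directing effects, and closing the ether in the presence of four phenolic hydroxyls and free C6–H positions. The key step exploits the contiguous C1(CH2)–C2(Br)–C3(Br) triad: a C1–C2 aryne flanked by the C3 bromine can take up the carbon arm at C1 and bromine at C2 in one operation, with the C3 bromine steering the addition. The symmetry means that one monomer supplies both halves.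

## Logic of the disconnections

15 is opened at one of its two equivalent benzylic C–O bonds, giving electrophile 13 and nucleophile 14. The cut is made there because the C4 hydroxyl para to C1 makes the benzylic carbon of 13 a latent quinone methide, so the bond can form without strong base, and because both partners descend from one intermediate. The gain is a halving of the molecule. The forward step must make the primary hydroxyl of 14 win over four phenolic oxygens and the free C6 positions, and must remove HBr without ionising the catechols.

14 is traced to 13 by exchanging the benzylic C–OH bond for C–Br. No separate synthesis of the nucleophile is then needed. The forward hydrolysis needs water in large excess and the substrate dilute, so that the alcohol formed does not alkylate itself.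

13 is traced to 12 by restoring the two O–CH3 bonds and replacing the benzylic C–Br by C–OH. Methyl ethers are kept because they come with the commercial phenol and are inert to organomagnesium reagents and peroxide. Their cleavage by a boron trihalide also delivers the benzylic bromide, which is why the ether is closed after dealkylation and not before. The forward step must avoid Friedel–Crafts self-alkylation by the benzylic cation and must leave the aryl bromides alone.

12 is traced to 11 by exchanging the benzylic C–O bond for a C–Si bond. The alkoxysilyl group is a masked hydroxyl that tolerates the organomagnesium chemistry of the key step. The forward oxidation has to be faster than protodesilylation of the benzylic C–Si bond.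

11 is cut at C1–CH2 and at C2–Br, leading to 4, 6 and 7. A vicinal difunctionalisation of a C1–C2 aryne sets two neighbouring substituents in one operation, with regiochemistry fixed by the C3 bromine rather than by competing directing groups. The pentasubstituted ring is reduced to a phenol-derived tetrasubstituted arene and two simple reagents. The forward step demands selective exchange at iodine, addition of the carbon nucleophile at C1 only, and an ortho-bromoaryl Grignard that survives until it is brominated.

6 is traced to 5 by cutting the C–Mg bond; direct magnesium insertion into the primary chloride is all that is asked.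

4 is traced to 3 by cutting the O–S bond. The phenolic oxygen is the future leaving group at C2, so the forward step only needs clean O-sulfonylation of a hindered but acidic phenol.

3 is traced to 2 by cutting the C–Br bond at the ring position between the hydroxyl and a methoxy group (future C3). The forward bromination must take the last position ortho to the hydroxyl without ipso attack at the iodinated carbon and without oxidising the ring.

2 is traced to 1 by cutting the C–I bond. Iodine goes in first because the first halogenation of 1 takes the most activated, least hindered site (ortho to OH, para to the 3-methoxy group), and that site must carry the exchangeable halogen (future C1).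

## Other disconnections considered

Alternative 1: The cut runs through C3–C4 and C5–C6 of each ring, a twofold retro-Diels–Alder to the bis(thiophene dioxide) ether A2 and two molecules of vinylene carbonate A3. Forward, each diene of A2 would add A3 across its alpha carbons and each bridged adduct would lose its sulfonyl bridge cheletropically. This would give the bis(dihydroarene carbonate) A1 with cis ring fusions, as meso and racemic forms that converge on aromatisation. Dehydrogenation and mild carbonate hydrolysis would finish the synthesis.
- In its favour: all five ring substituents are fixed by connectivity. The ether is present from the start, and the catechols are released from carbonates by mild hydrolysis. On the end-game this alternative is better than the chosen plan, which needs BBr3 and a late chemoselective etherification.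
- Against it: A2 is not an article of commerce. Its 4,5-dibromo pattern with a free alpha position runs against the alpha preference of thiophene bromination. Oxidising an electron-poor dibromothiophene to the dioxide needs forcing peracids, and thiophene dioxides with a free alpha position tend to dimerise. A3 is a sluggish dienophile that needs heat. A1 must be dehydrogenated, while the easier path for such a dihydroarene diol derivative is beta-elimination of a C–O bond, which would give a phenol with one oxygen lost.
- Comparison: on regiochemical security the two plans are equal, since both rely on connectivity. On mechanism the chosen aryne step is one low-temperature operation, against a thermal cycloaddition plus an oxidation that must beat elimination on both halves. On step economy the alternative is expected to be no shorter once A2 has to be built.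

Alternative 2: The cut removes the C4–O and C5–O bonds. Forward, whole cells expressing toluene dioxygenase would cis-dihydroxylate 1,2-dibromobenzene A4 to the dihydrodiol A5, and dehydrogenation would give 3,4-dibromocatechol A6.
- In its favour: one step from a bulk arene puts both oxygens next to the bromines. No protecting groups are needed and the catechol is obtained free. On oxygen introduction and atom economy this alternative is better than the chosen plan, which buys its oxygens as methyl ethers and must cleave them with BBr3.
- Against it: the two stereocentres of A5 are made enantioselectively only to be erased, since the target is achiral. A5 dehydrates easily to monophenols, and fermentation equipment is required. A6 still lacks the carbon arm, which has to enter at C1 (para to the C4 hydroxyl, beside a bromine) in competition with C6 (ortho to the C5 hydroxyl).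
- Comparison: the arm placement rests on directing effects, whereas the chosen plan fixes C1 by the aryne. The final ether closure would be the same as in the chosen plan, so the two are equal there. On step count the alternative could be shorter, but only if the C1 functionalisation is selective.

Alternative 3: The cut removes all four C–Br bonds. Forward, the preformed ether A7, bis(4-hydroxy-3-methoxybenzyl) ether, would be treated with four equivalents of an electrophilic brominating agent in a buffered carboxylic acid medium to give A8, brominated at C3 and C2 of both rings.
- In its favour: this is the shortest route. The ether exists from the outset, and the expected order of substitution (first ortho to the C4 hydroxyl, then para to the C5 methoxy group) matches the normal behaviour of such rings. On step economy it is clearly better than the chosen plan.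
- Against it: each ring of A7 is a para-hydroxybenzyl ether. Ipso attack at C1 would expel the benzylic carbon, and acid released by substitution would open the ether through the quinone methide, hence the buffer. The second bromination of each ring needs more forcing conditions than the ether is likely to tolerate, and eight substitution events must all go cleanly. A8 also keeps two methyl ethers, whose removal needs boron or aluminium halides that cleave the dibenzyl ether, so the route would fall back to the monomeric bromide and the same last step as the chosen plan.
- Comparison: on regiochemistry the two plans are roughly equal. On functional-group compatibility the chosen plan is safer, because every ring substituent is placed before the fragile ether exists, at the cost of more steps.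

Key step: step 5

Remark: ring positions are numbered as in the target throughout. On this numbering 4 carries iodine at C1, the triflate at C2 and bromine at C3, so no structure needed correction. The one design change is that 6 serves as both exchange reagent and nucleophile, so that no other organomagnesium species can add to the aryne.

## Route

Step 1
Reactants: 1 3,4-dimethoxyphenol
Product: 2 2-iodo-4,5-dimethoxyphenol
Conditions: NIS (1.05 equiv), MeCN, −10 °C → rt, dark
Reagents that add atoms: N-iodosuccinimide, O=C1CCC(=O)N1I
Why: Electrophilic aromatic iodination of a highly activated phenol; the position ortho to the hydroxyl and para to the 3-methoxy group is the most activated and least hindered, so monoiodination should occur there before the crowded site between OH and OMe reacts.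

Step 2
Reactants: 2 2-iodo-4,5-dimethoxyphenol
Product: 3 2-bromo-6-iodo-3,4-dimethoxyphenol
Conditions: NBS (1.0 equiv), i-Pr2NH (10 mol %), CH2Cl2, −20 → 0 °C, dark, anhydrous
Reagents that add atoms: N-bromosuccinimide, O=C1CCC(=O)N1Br
Why: Amine-catalysed ortho-bromination of a phenol; the only remaining position ortho to the hydroxyl is also ortho to a methoxy group and is far more activated than the last free ring position, which is meta to the hydroxyl. Cold anhydrous conditions and one equivalent of reagent should suppress ipso attack at the C–I carbon and oxidation to a quinone.

Step 3
Reactants: 3 2-bromo-6-iodo-3,4-dimethoxyphenol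
Product: 4 2-bromo-6-iodo-3,4-dimethoxyphenyl trifluoromethanesulfonate
Conditions: Tf2O (1.2 equiv), pyridine (2 equiv), CH2Cl2, 0 °C
Reagents that add atoms: trifluoromethanesulfonic anhydride, O=S(=O)(OS(=O)(=O)C(F)(F)F)C(F)(F)F
Why: O-Sulfonylation of a phenol; the two ortho halogens raise its acidity and do not prevent the oxygen from reaching sulfur.

Step 4
Reactants: 5 (chloromethyl)(isopropoxy)dimethylsilane
Product: 6 (isopropoxydimethylsilyl)methylmagnesium chloride (titrated THF solution)
Conditions: Mg turnings (1.2 equiv), BrCH2CH2Br (3 mol %), THF, rt → 45 °C
Reagents that add atoms: magnesium, [Mg]
Why: Grignard formation by magnesium insertion into a primary alkyl chloride; the alpha-silyl Grignard is a stable hydroxymethyl anion equivalent whose Si–O-i-Pr group later allows oxidation.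

Step 5
Reactants: 4 2-bromo-6-iodo-3,4-dimethoxyphenyl trifluoromethanesulfonate; 6 (isopropoxydimethylsilyl)methylmagnesium chloride; 7 1,2-dibromotetrachloroethane
Product: 11 (2,3-dibromo-4,5-dimethoxybenzyl)(isopropoxy)dimethylsilane, via arylmagnesium triflate 8 (not isolated), via 3-bromo-4,5-dimethoxybenzyne 9 (not isolated), via ortho-bromoaryl Grignard 10 (not isolated)
Conditions: 4 added slowly to 6 (2.5 equiv), THF, −78 °C, 1 h, kept below −50 °C; then 7 (3.0 equiv), THF, −78 → 0 °C; aq NH4Cl; crude 11 used directly
Reagents that add atoms: none
Why: Iodine–magnesium exchange by 6 at the C1 iodide (far faster than at the C3 bromide and activated by the ortho sulfonate) gives 8, which loses magnesium chloride triflate already at −78 °C; only the C2 triflate is ortho to the C–Mg bond, so aryne 9 can form only across C1–C2. A second equivalent of 6 adds to the strained triple bond (aryne carbomagnesiation), and aryl Grignard 10 then takes bromine from 7, which fragments to tetrachloroethene. The closest known reaction type is aryne generation from ortho-iodoaryl triflates with silylmethyl Grignard reagents, combined with Grignard addition to a 3-haloaryne and electrophilic quench of the ortho-magnesiated arene. No ring is closed and no stereocentre is formed. The selectivity needed is C–C bond formation at C1: the inductively withdrawing C3 bromine distorts the aryne so that C1 is the more electrophilic terminus and the carbanion develops at C2 next to bromine, and C1 (beside C6–H) is also the sterically open end. Using 6 for exchange and addition keeps any other carbon nucleophile out of the flask, and adding 4 to excess 6 keeps the aryne from meeting aryl Grignards in quantity. Holding 10 below about −50 °C until 7 is present should prevent loss of magnesium bromide chloride toward a second aryne across C2–C3.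

Step 6
Reactants: 11 (2,3-dibromo-4,5-dimethoxybenzyl)(isopropoxy)dimethylsilane
Product: 12 (2,3-dibromo-4,5-dimethoxyphenyl)methanol
Conditions: 30% aq H2O2, KF, KHCO3, THF/MeOH (1:1), rt
Reagents that add atoms: hydrogen peroxide, OO
Why: Tamao–Fleming oxidation: peroxide adds to the fluoride-activated alkoxysilane, the benzyl group migrates from silicon to oxygen, and hydrolysis of the Si–O bond releases the primary alcohol. Aryl bromides and methyl ethers are inert to these mildly basic conditions.

Step 7
Reactants: 12 (2,3-dibromo-4,5-dimethoxyphenyl)methanol
Product: 13 3,4-dibromo-5-(bromomethyl)benzene-1,2-diol
Conditions: BBr3 (4 equiv), CH2Cl2, −78 °C → rt; ice-water quench, rapid extraction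
Reagents that add atoms: boron tribromide, BrB(Br)Br
Why: Lewis acid dealkylation of both aryl methyl ethers (bromide attacks the methyl group of the O–B complex); the same reagent converts the benzylic hydroxyl into the bromide, as expected for a benzylic alcohol with a para oxygen. The aryl bromides are untouched and the catechol is freed from its borate on quench.

Step 8
Reactants: 13 3,4-dibromo-5-(bromomethyl)benzene-1,2-diol (one part of the batch)
Product: 14 3,4-dibromo-5-(hydroxymethyl)benzene-1,2-diol
Conditions: acetone/H2O (1:1), high dilution, 25 °C, Ar
Reagents that add atoms: water, O
Why: Solvolysis of a para-hydroxybenzyl bromide: the C4 hydroxyl assists ionisation (quinone methide or benzylic cation), and water in large excess over a dilute substrate should capture it to give the alcohol and not an ether.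

Step 9
Reactants: 13 3,4-dibromo-5-(bromomethyl)benzene-1,2-diol; 14 3,4-dibromo-5-(hydroxymethyl)benzene-1,2-diol
Product: 15 bis(2,3-dibromo-4,5-dihydroxybenzyl) ether
Conditions: 14 (2 equiv), 2,6-di-tert-butyl-4-methylpyridine (1.1 equiv), 4 Å MS, MeCN, 13 added over 4 h, 0 °C → rt, Ar; excess 14 recovered
Reagents that add atoms: none
Why: Alkylation of an alcohol by a para-hydroxybenzyl halide (Williamson-type etherification through the quinone methide). The primary hydroxyl of 14, kept in excess while 13 is added slowly, is a better neutral nucleophile than the un-ionised, bromine-deactivated catechol oxygens or C6. The hindered pyridine removes HBr, which would reopen the ether, without deprotonating the catechols.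

## Compound list

1 | 3,4-dimethoxyphenol | COc1ccc(O)cc1OC | starting material
2 | 2-iodo-4,5-dimethoxyphenol | COc1cc(O)c(I)cc1OC | intermediate
3 | 2-bromo-6-iodo-3,4-dimethoxyphenol | COc1cc(I)c(O)c(Br)c1OC | intermediate
4 | 2-bromo-6-iodo-3,4-dimethoxyphenyl trifluoromethanesulfonate | COc1cc(I)c(OS(=O)(=O)C(F)(F)F)c(Br)c1OC | intermediate
5 | (chloromethyl)(isopropoxy)dimethylsilane | CC(C)O[Si](C)(C)CCl | starting material
6 | (isopropoxydimethylsilyl)methylmagnesium chloride | CC(C)O[Si](C)(C)C[Mg]Cl | intermediate
7 | 1,2-dibromotetrachloroethane | BrC(Cl)(Cl)C(Cl)(Cl)Br | starting material
8 | [3-bromo-4,5-dimethoxy-2-(trifluoromethylsulfonyloxy)phenyl]magnesium chloride | COc1cc([Mg]Cl)c(OS(=O)(=O)C(F)(F)F)c(Br)c1OC | intermediate (not isolated)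
9 | 3-bromo-4,5-dimethoxybenzyne | COC1=CC#CC(Br)=C1OC | intermediate (not isolated)
10 | {2-bromo-3,4-dimethoxy-6-[(isopropoxydimethylsilyl)methyl]phenyl}magnesium chloride | COc1cc(C[Si](C)(C)OC(C)C)c([Mg]Cl)c(Br)c1OC | intermediate (not isolated)
11 | (2,3-dibromo-4,5-dimethoxybenzyl)(isopropoxy)dimethylsilane | COc1cc(C[Si](C)(C)OC(C)C)c(Br)c(Br)c1OC | intermediate
12 | (2,3-dibromo-4,5-dimethoxyphenyl)methanol | COc1cc(CO)c(Br)c(Br)c1OC | intermediate
13 | 3,4-dibromo-5-(bromomethyl)benzene-1,2-diol | Oc1cc(CBr)c(Br)c(Br)c1O | intermediate
14 | 3,4-dibromo-5-(hydroxymethyl)benzene-1,2-diol | Oc1cc(CO)c(Br)c(Br)c1O | intermediate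
15 | bis(2,3-dibromo-4,5-dihydroxybenzyl) ether | Oc1cc(COCc2cc(O)c(O)c(Br)c2Br)c(Br)c(Br)c1O | target

## Step count and least certain steps

Total step count: 9. Longest linear sequence: 8 steps (steps 1, 2, 3, 5, 6, 7, 8, 9, from 1 to 15); step 4 is a one-step side branch.

Step 5 (key step). The most likely failure is at the crowded C2–magnesium bond of 10, which lies between the silylmethyl arm and the C3 bromine. Bromine transfer may be incomplete, or 10 may lose magnesium bromide chloride to a second aryne if the mixture has to be warmed to finish the slow addition of the weakly nucleophilic alpha-silyl Grignard. Either process costs the C2–Br bond while the C1–C bond still forms. The fallback sets out from 4 and 6. The same exchange, aryne formation and carbomagnesiation are run, but 10 is protonated with methanol at −78 °C to give (3-bromo-4,5-dimethoxybenzyl)(isopropoxy)dimethylsilane F1. Oxidation as in step 6 gives (3-bromo-4,5-dimethoxyphenyl)methanol F2. The C2 bromine is then introduced by electrophilic aromatic bromination (NBS, MeCN, 0 °C), which should go para to the C5 methoxy group as in vanillin-type rings, and the route is rejoined at 12.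

Step 9. The most likely failure is capture of the quinone methide from 13 by a phenolic oxygen or by C6 of another ring in place of the benzylic hydroxyl of 14, which would lead to oligomeric aryl ethers and diarylmethanes. The fallback masks the phenols and sets out from 14.
- Silylation with TBSCl and imidazole in DMF should give tert-butyl{[2,3-dibromo-4,5-bis(tert-butyldimethylsilyloxy)benzyl]oxy}dimethylsilane F3.
- Selective cleavage of the alkyl silyl ether (AcOH/THF/H2O) gives [2,3-dibromo-4,5-bis(tert-butyldimethylsilyloxy)phenyl]methanol F4.
- Part of it is converted by an Appel reaction (CBr4, PPh3) into 2,3-dibromo-4,5-bis(tert-butyldimethylsilyloxy)benzyl bromide F5.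
- The two are joined under neutral silver promotion (silver trifluoromethanesulfonate AgOSO2CF3, 2,6-di-tert-butyl-4-methylpyridine, CH2Cl2) to bis[2,3-dibromo-4,5-bis(tert-butyldimethylsilyloxy)benzyl] ether F6.
- Buffered fluoride (TBAF, AcOH, THF, 0 °C) removes the silyl groups without touching the ether, and the route is rejoined at 15.

Step 2. The most likely failure is ipso attack of the brominating agent at the iodine-bearing carbon, the most activated ring position, with halogen scrambling, or oxidation of the para-methoxyphenol to a quinone. The fallback sets out from 1 and places the bromine by directed metalation before iodination.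
- Protection (MOMCl, i-Pr2NEt) gives 1,2-dimethoxy-4-(methoxymethoxy)benzene F7.
- Lithiation with n-BuLi at the position flanked by the two directing oxygens, then quench with 7, gives 2-bromo-3,4-dimethoxy-1-(methoxymethoxy)benzene F8.
- Acidic methanolysis gives 2-bromo-3,4-dimethoxyphenol F9.
- Iodination with NIS at the only position ortho to the hydroxyl (also para to the 3-methoxy group) rejoins the route at 3.

Step 6. The most likely failure is fluoride- or base-induced protodesilylation of the benzylic C–Si bond competing with peroxide oxidation, because the dibromoaryl-stabilised benzyl anion is a fair leaving group from silicon. The fallback sets out from 11 and makes use of that cleavage. TBAF in wet THF should give 2,3-dibromo-4,5-dimethoxytoluene F10. Wohl–Ziegler bromination (NBS, AIBN, PhCF3, reflux) gives 2,3-dibromo-1-(bromomethyl)-4,5-dimethoxybenzene F11. BBr3 dealkylation as in step 7 then rejoins the route at 13, bypassing 12.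

## Further compounds

F1 | step 5 | (3-bromo-4,5-dimethoxybenzyl)(isopropoxy)dimethylsilane | COc1cc(C[Si](C)(C)OC(C)C)cc(Br)c1OC
F2 | step 5 | (3-bromo-4,5-dimethoxyphenyl)methanol | COc1cc(CO)cc(Br)c1OC
F3 | step 9 | tert-butyl{[2,3-dibromo-4,5-bis(tert-butyldimethylsilyloxy)benzyl]oxy}dimethylsilane | CC(C)(C)[Si](C)(C)OCc1cc(O[Si](C)(C)C(C)(C)C)c(O[Si](C)(C)C(C)(C)C)c(Br)c1Br
F4 | step 9 | [2,3-dibromo-4,5-bis(tert-butyldimethylsilyloxy)phenyl]methanol | OCc1cc(O[Si](C)(C)C(C)(C)C)c(O[Si](C)(C)C(C)(C)C)c(Br)c1Br
F5 | step 9 | 2,3-dibromo-4,5-bis(tert-butyldimethylsilyloxy)benzyl bromide | BrCc1cc(O[Si](C)(C)C(C)(C)C)c(O[Si](C)(C)C(C)(C)C)c(Br)c1Br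
F6 | step 9 | bis[2,3-dibromo-4,5-bis(tert-butyldimethylsilyloxy)benzyl] ether | CC(C)(C)[Si](C)(C)Oc1cc(COCc2cc(O[Si](C)(C)C(C)(C)C)c(O[Si](C)(C)C(C)(C)C)c(Br)c2Br)c(Br)c(Br)c1O[Si](C)(C)C(C)(C)C
F7 | step 2 | 1,2-dimethoxy-4-(methoxymethoxy)benzene | COCOc1ccc(OC)c(OC)c1
F8 | step 2 | 2-bromo-3,4-dimethoxy-1-(methoxymethoxy)benzene | COCOc1ccc(OC)c(OC)c1Br
F9 | step 2 | 2-bromo-3,4-dimethoxyphenol | COc1ccc(O)c(Br)c1OC
F10 | step 6 | 2,3-dibromo-4,5-dimethoxytoluene | COc1cc(C)c(Br)c(Br)c1OC
F11 | step 6 | 2,3-dibromo-1-(bromomethyl)-4,5-dimethoxybenzene | COc1cc(CBr)c(Br)c(Br)c1OC
A1 | alternative 1 | bis[(6,7-dibromo-2-oxo-3a,7a-dihydro-1,3-benzodioxol-5-yl)methyl] ether, cis ring fusions, one diastereomer drawn | O=C1O[C@H]2C=C(COCC3=C[C@H]4OC(=O)O[C@H]4C(Br)=C3Br)C(Br)=C(Br)[C@H]2O1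
A2 | alternative 1 | bis[(4,5-dibromo-1,1-dioxidothiophen-3-yl)methyl] ether | O=S1(=O)C=C(COCC2=CS(=O)(=O)C(Br)=C2Br)C(Br)=C1Br
A3 | alternative 1 | vinylene carbonate | O=C1OC=CO1
A4 | alternative 2 | 1,2-dibromobenzene | Brc1ccccc1Br
A5 | alternative 2 | (1S,2S)-3,4-dibromocyclohexa-3,5-diene-1,2-diol | O[C@H]1C=CC(Br)=C(Br)[C@H]1O
A6 | alternative 2 | 3,4-dibromobenzene-1,2-diol | Oc1ccc(Br)c(Br)c1O
A7 | alternative 3 | bis(4-hydroxy-3-methoxybenzyl) ether | COc1cc(COCc2ccc(O)c(OC)c2)ccc1O
A8 | alternative 3 | bis(2,3-dibromo-4-hydroxy-5-methoxybenzyl) ether | COc1cc(COCc2cc(OC)c(O)c(Br)c2Br)c(Br)c(Br)c1O
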